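The ratio of Z charged to X charged comes first, because each L made takes one Z. L therefore cannot pass that ratio, the Z ceiling 100 %, which is the same for teal and amber.

the same everywhere: X 0.10 M
- Saturday's: Z 0.10 M; J 0.015 M; temperature 118 °C; run made earlier
- Sunday's: Z 0.10 M; J 0.019 M; temperature 134 °C; run made earlier
- teal: Z 0.100 M; J 0.0120 M; at 110 °C throughout; time 20 h
- amber: Z 0.100 M; J 0.0200 M; at 110 °C until 6.0 h, from then on at 140 °C; time 20 h

| run | time / h | L / % | X / % |
|---|---|---|---|
| Saturday's | 0.833 | 0.2 | 99.3 |
| Saturday's | 1.50 | 1.6 | 98.0 |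
| Saturday's | 3.00 | 0 | 94.9 |
| Saturday's | 5.00 | 6.3 | 84.4 |
| Saturday's | 10.0 | 67.4 | 10.2 |
| Sunday's | 0.250 | 1.4 | 97.1 |
| Sunday's | 0.833 | 0 | 94.5 |
| Sunday's | 1.50 | 2.4 | 90.9 |
| Sunday's | 2.50 | 11.8 | 69.7 |
| Sunday's | 3.00 | 27.0 | 47.9 |

(readings scatter by 1 percentage point)

* the flask that ends with the higher amount of L, in percent of the X charged, or "neither" when 2 percentage points or less lies between them (teal / amber / neither)
* final L, as a percentage of the X charged, in teal
* final L, as a percentage of the X charged, in amber

- in percentages every species weighs as the X in it: one D counts as two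
- for L the D and Q are counted in
- as a solid, counted per litre of solution: Q
- steps that have been proposed: X + Z + L -> 2 L; X + Z -> L; X + L <-> D; Q <-> L; X + J -> E
- in an amount of L, one D counts as one L

Taken in turn, the numbers weigh differently. With X held, an error in Z moves the ceiling point for point. J has a cap of its own, since X + J → E can take no more X than the J charged, which is 12.0 % of the X in teal and 20.0 % in amber. Timing weighs more than J: Saturday's readings of L rose by 61 percentage points between 5.00 h and 10.0 h, against a J charge worth 15.0 % of its X. The number to know well is therefore how far along that rise each flask stands at 20 h. This reckoning of my own gives bounds and not the forecast's numbers: with its X used up, teal lies between 88.0 % and the ceiling, and amber, with its X used up, between 80.0 % and the ceiling. Teal, at 110 °C, is colder than Saturday's 118 °C, so its X may not be used up by 20 h.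

The forecast says amber, with amber at 86 % and teal at 81 %, the teal number on the ground that "Teal's timescale is about twice Saturday's".

The flasks give 80.3 % in teal and 87.3 % in amber, so amber ends higher, as forecast.

    X + Z + L → 2 L (k = 4.25 M⁻² min⁻¹, Ea = 65.0 kJ mol⁻¹)
    X + Z → L (k = 2.80 × 10⁻⁵ M⁻¹ min⁻¹, Ea = 95.0 kJ mol⁻¹)
    X + L ⇌ D, settled at all times (K = 25.4 M⁻¹, ΔH = 0 kJ mol⁻¹)
    Q ⇌ L, rate k4*(cs4 - [L]) while solid is left; crystals form when [L] > cs4 (solubility = 0.0530 M, k = 0.0911 min⁻¹)
    X + J → E (k = 0.0126 M⁻¹ min⁻¹, Ea = 79.0 kJ mol⁻¹)
    (constants at 110 °C)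

Amber has come to rest: X stands at 0.0693 % at 20.0 h, and L at 200 h is still 87.4 %. Of its 13 points below the ceiling, E holds 12.6 %. Teal has not: at 20.0 h it holds X 5.48 %, D 14.9 % and 20 % of its Z, and at 200 h its L reaches 92.9 %, higher than amber's 87.4 %. The order belongs to the asked time: teal's answer has moved 5 points at 17.4 h and at 25.0 h.

A neighbour of amber charged with 0.040 M of Z has a ceiling of 40.0 %. It ends at 40.0 % of L, with 0.10 % of its Z and 25 % of its X left, so there Z is the limiting reagent.

(The readings stem from a simulated flask for substances that don't exist, noise included.)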